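**Plan**

- Retrosynthesis: the C1–C2 bond, the C1–OMe bond and the C3–H bond are removed together, leaving a (Z)-2-benzyl-3-arylacrylate, CO and methanol. The C2=C3 alkene is then cut by olefination into the ring A aldehyde and a phosphonoacetate, the C3–CH2(ring B) bond by alkylation, and the prenyl group is cut from ring B.
- Enabling feature: C1 is a methyl ester on benzylic C2 (which carries ring A), and C3 carries only one hydrogen besides C4 and the ring B benzyl group. The C1 ester and both stereocentres can therefore come from adding H and CO2Me to one face of a C2=C3 alkene.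
- Forward: ring B is prenylated, silylated and converted to a benzylic bromide, which alkylates a diphenyl phosphonoacetate 2-(trimethylsilyl)ethyl ester. Z-selective olefination with the silylated ring A aldehyde joins C2=C3, hydromethoxycarbonylation adds C1, and fluoride frees the C4 acid and both phenols. No ring is formed.
- Stereochemistry: the erythro relationship comes from syn addition to the Z alkene (ring A cis to the C4 ester); the absolute (2S,3S) sense comes from the chiral bisphosphine on palladium.

Key step: step 10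

Remark 1: numbering is C1 = methyl ester carbon, C2 = CH bearing ring A (4-hydroxyphenyl), C3 = CH bearing the ring B benzyl group, C4 = carboxyl carbon; the target is taken as (2S,3S), as drawn.
Remark 2: both phenols are carried as triisopropylsilyl ethers because these tolerate alkoxide bases and sulfonic acid in methanol better than smaller silyl ethers.
Remark 3: the sense of induction of the bisphosphine in step 10 cannot be derived from precedent; the ligand is defined as the enantiomer that proves to give the (2S,3S) diester.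

**Route**

Step 1
Reactants: 1 4-hydroxybenzaldehyde; 2 prenyl bromide (1-bromo-3-methylbut-2-ene)
Product: 3 4-hydroxy-3-(3-methylbut-2-enyl)benzaldehyde
Conditions: KOH (10 % aq.), 25 °C
Reagents that add atoms: none
Why: Ortho C-alkylation of the phenoxide by the allylic bromide (C-prenylation, with water solvating the phenoxide oxygen and steering the electrophile to carbon) is the usual direct route to this known aldehyde, the para position being blocked by the formyl group.

Step 2
Reactants: 3 4-hydroxy-3-(3-methylbut-2-enyl)benzaldehyde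
Product: 4 3-(3-methylbut-2-enyl)-4-(triisopropylsilyloxy)benzaldehyde
Conditions: TIPSCl, imidazole, DMAP (cat.), DMF, 25 °C
Reagents that add atoms: chlorotriisopropylsilane, CC(C)[Si](Cl)(C(C)C)C(C)C
Why: Imidazole-mediated O-silylation of the phenol gives an aryl triisopropylsilyl ether that should outlast the later bases and the acidic carbonylation medium and keeps the phenol from adding to the prenyl alkene.

Step 3
Reactants: 4 3-(3-methylbut-2-enyl)-4-(triisopropylsilyloxy)benzaldehyde
Product: 5 [3-(3-methylbut-2-enyl)-4-(triisopropylsilyloxy)phenyl]methanol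
Conditions: NaBH4, MeOH–THF, 0 °C
Reagents that add atoms: none
Why: Borohydride reduction of the aldehyde is chemoselective beside the alkene and the aryl silyl ether.

Step 4
Reactants: 5 [3-(3-methylbut-2-enyl)-4-(triisopropylsilyloxy)phenyl]methanol
Product: 6 4-(bromomethyl)-2-(3-methylbut-2-enyl)-1-(triisopropylsilyloxy)benzene
Conditions: CBr4, PPh3, CH2Cl2, 0 °C
Reagents that add atoms: carbon tetrabromide, BrC(Br)(Br)Br
Why: Appel bromination converts the benzylic alcohol to the bromide under neutral conditions that spare the prenyl alkene and the silyl ether.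

Step 5
Reactants: 7 2-(trimethylsilyl)ethanol; 8 bromoacetyl bromide
Product: 9 2-(trimethylsilyl)ethyl bromoacetate
Conditions: pyridine, CH2Cl2, 0 °C
Reagents that add atoms: none
Why: O-Acylation of the alcohol by the acyl bromide (esterification) is far faster than substitution at the alkyl bromide, and the 2-(trimethylsilyl)ethyl ester is chosen because fluoride can later remove it beside a methyl ester.

Step 6
Reactants: 9 2-(trimethylsilyl)ethyl bromoacetate; 10 diphenyl phosphite
Product: 11 2-(trimethylsilyl)ethyl (diphenoxyphosphoryl)acetate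
Conditions: Et3N, CH2Cl2, 0 °C → 25 °C
Reagents that add atoms: none
Why: Michaelis–Becker-type P-alkylation of the diaryl phosphite by the bromoacetate under amine base is the standard preparation of diaryl phosphonoacetates for Z-selective olefination.

Step 7
Reactants: 11 2-(trimethylsilyl)ethyl (diphenoxyphosphoryl)acetate; 6 4-(bromomethyl)-2-(3-methylbut-2-enyl)-1-(triisopropylsilyloxy)benzene
Product: 12 2-(trimethylsilyl)ethyl 2-(diphenoxyphosphoryl)-3-[3-(3-methylbut-2-enyl)-4-(triisopropylsilyloxy)phenyl]propanoate (racemic)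
Conditions: NaH, THF–DMF, 0 °C → 25 °C
Reagents that add atoms: none
Why: C-Alkylation of the stabilised phosphonoacetate anion by the reactive benzylic bromide is the usual way to alpha-substituted diaryl phosphonoacetates, and the racemic centre it creates disappears in the olefination.

Step 8
Reactants: 1 4-hydroxybenzaldehyde
Product: 13 4-(triisopropylsilyloxy)benzaldehyde
Conditions: TIPSCl, imidazole, DMF, 25 °C
Reagents that add atoms: chlorotriisopropylsilane, CC(C)[Si](Cl)(C(C)C)C(C)C
Why: Imidazole-mediated O-silylation protects the ring A phenol with the same fluoride-labile group as ring B.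

Step 9
Reactants: 12 2-(trimethylsilyl)ethyl 2-(diphenoxyphosphoryl)-3-[3-(3-methylbut-2-enyl)-4-(triisopropylsilyloxy)phenyl]propanoate; 13 4-(triisopropylsilyloxy)benzaldehyde
Product: 14 2-(trimethylsilyl)ethyl (Z)-2-{[3-(3-methylbut-2-enyl)-4-(triisopropylsilyloxy)phenyl]methyl}-3-[4-(triisopropylsilyloxy)phenyl]prop-2-enoate
Conditions: KOt-Bu, THF, −78 °C → 0 °C
Reagents that add atoms: none
Why: Z-selective Horner–Wadsworth–Emmons olefination with a diaryl phosphonate (Ando variant), in which the electron-poor phosphorus makes elimination from the first-formed adduct faster than its equilibration, should place ring A cis to the ester.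

Step 10
Reactants: 14 2-(trimethylsilyl)ethyl (Z)-2-{[3-(3-methylbut-2-enyl)-4-(triisopropylsilyloxy)phenyl]methyl}-3-[4-(triisopropylsilyloxy)phenyl]prop-2-enoate; 15 carbon monoxide; 16 methanol
Product: 17 1-methyl 4-[2-(trimethylsilyl)ethyl] (2S,3S)-3-{[3-(3-methylbut-2-enyl)-4-(triisopropylsilyloxy)phenyl]methyl}-2-[4-(triisopropylsilyloxy)phenyl]butanedioate
Conditions: Pd(OAc)2 (5 mol %), DTBM-SEGPHOS (6 mol %, enantiomer as required for 17), MeSO3H (10 mol %), CO (30 bar), MeOH (5 equiv), ClCH2CH2Cl, 50 °C
Reagents that add atoms: none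
Why: Proposed new method: a cationic divalent palladium hydride, generated from Pd(OAc)2, the chiral bisphosphine and MeSO3H, should insert the C2=C3 alkene with hydrogen going to C3 and palladium to benzylic C2 (an eta-3 benzyl complex, also beta to the ester), after which CO inserts into the C2–Pd bond with retention and methanolysis of the acyl gives the methyl ester and returns the hydride. The closest known reaction types are the palladium-catalysed asymmetric Markovnikov hydromethoxycarbonylation of vinyl arenes and the syn-stereospecific alkoxycarbonylation of 1,2-disubstituted alkenes, but a trisubstituted 2-benzylcinnamate has not been shown to react in this way. No ring is closed. C2 and C3 are created together: syn delivery of H and CO2Me to the Z alkene, in which ring A is cis to the C4 ester, fixes the erythro relationship, and the chiral bisphosphine is relied on to select the C2-Re/C3-Re face, which corresponds to (2S,3S). The step needs acyl delivery to C2 and not C3, CO capture faster than reversible beta-hydride elimination (which would scramble the alkene geometry or move the alkene toward ring B) and no reaction at the prenyl alkene; these are secured by the eta-3 benzyl stabilisation from electron-rich ring A, by the fact that the only beta-hydrogen of the C2 palladium alkyl is the one just delivered, by the high CO pressure and by the slower insertion of the unactivated trisubstituted prenyl alkene. The aryl silyl ethers keep the ring B phenol from cyclising onto the prenyl group under the acid, and the small excess of methanol with catalytic acid should leave the hindered 2-(trimethylsilyl)ethyl ester untransesterified.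

Step 11
Reactants: 17 1-methyl 4-[2-(trimethylsilyl)ethyl] (2S,3S)-3-{[3-(3-methylbut-2-enyl)-4-(triisopropylsilyloxy)phenyl]methyl}-2-[4-(triisopropylsilyloxy)phenyl]butanedioate
Product: 18 asperteretal G2, (2S,3S)-2-{[4-hydroxy-3-(3-methylbut-2-enyl)phenyl]methyl}-3-(4-hydroxyphenyl)-4-methoxy-4-oxobutanoic acid
Conditions: TASF [(Me2N)3S+ Me3SiF2−], DMF, 0 °C → 25 °C; then aq. HCl (pH 3)
Reagents that add atoms: none
Why: Fluoride-induced fragmentation of the 2-(trimethylsilyl)ethyl ester (to carboxylate, ethylene and Me3SiF) and fluoride cleavage of both aryl silyl ethers occur in one operation with a mild anhydrous fluoride source that leaves the methyl ester alone, and the phenoxide and carboxylate formed first lower the C–H acidity at C2 and C3 so that neither stereocentre should epimerise.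

**Compound list**

1 | 4-hydroxybenzaldehyde | O=Cc1ccc(O)cc1 | starting material
2 | prenyl bromide (1-bromo-3-methylbut-2-ene) | CC(C)=CCBr | starting material
3 | 4-hydroxy-3-(3-methylbut-2-enyl)benzaldehyde | O=Cc1ccc(O)c(CC=C(C)C)c1 | intermediate
4 | 3-(3-methylbut-2-enyl)-4-(triisopropylsilyloxy)benzaldehyde | O=Cc1ccc(O[Si](C(C)C)(C(C)C)C(C)C)c(CC=C(C)C)c1 | intermediate
5 | [3-(3-methylbut-2-enyl)-4-(triisopropylsilyloxy)phenyl]methanol | OCc1ccc(O[Si](C(C)C)(C(C)C)C(C)C)c(CC=C(C)C)c1 | intermediate
6 | 4-(bromomethyl)-2-(3-methylbut-2-enyl)-1-(triisopropylsilyloxy)benzene | BrCc1ccc(O[Si](C(C)C)(C(C)C)C(C)C)c(CC=C(C)C)c1 | intermediate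
7 | 2-(trimethylsilyl)ethanol | C[Si](C)(C)CCO | starting material
8 | bromoacetyl bromide | BrCC(Br)=O | starting material
9 | 2-(trimethylsilyl)ethyl bromoacetate | C[Si](C)(C)CCOC(=O)CBr | intermediate
10 | diphenyl phosphite | O=[PH](Oc1ccccc1)Oc1ccccc1 | starting material
11 | 2-(trimethylsilyl)ethyl (diphenoxyphosphoryl)acetate | C[Si](C)(C)CCOC(=O)CP(=O)(Oc1ccccc1)Oc1ccccc1 | intermediate
12 | 2-(trimethylsilyl)ethyl 2-(diphenoxyphosphoryl)-3-[3-(3-methylbut-2-enyl)-4-(triisopropylsilyloxy)phenyl]propanoate (racemic) | C[Si](C)(C)CCOC(=O)C(Cc1ccc(O[Si](C(C)C)(C(C)C)C(C)C)c(CC=C(C)C)c1)P(=O)(Oc1ccccc1)Oc1ccccc1 | intermediate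
13 | 4-(triisopropylsilyloxy)benzaldehyde | O=Cc1ccc(O[Si](C(C)C)(C(C)C)C(C)C)cc1 | intermediate
14 | 2-(trimethylsilyl)ethyl (Z)-2-{[3-(3-methylbut-2-enyl)-4-(triisopropylsilyloxy)phenyl]methyl}-3-[4-(triisopropylsilyloxy)phenyl]prop-2-enoate | C[Si](C)(C)CCOC(=O)/C(Cc1ccc(O[Si](C(C)C)(C(C)C)C(C)C)c(CC=C(C)C)c1)=C\c1ccc(O[Si](C(C)C)(C(C)C)C(C)C)cc1 | intermediate
15 | carbon monoxide | [C-]#[O+] | starting material
16 | methanol | CO | starting material
17 | 1-methyl 4-[2-(trimethylsilyl)ethyl] (2S,3S)-3-{[3-(3-methylbut-2-enyl)-4-(triisopropylsilyloxy)phenyl]methyl}-2-[4-(triisopropylsilyloxy)phenyl]butanedioate | COC(=O)[C@H](c1ccc(O[Si](C(C)C)(C(C)C)C(C)C)cc1)[C@H](Cc1ccc(O[Si](C(C)C)(C(C)C)C(C)C)c(CC=C(C)C)c1)C(=O)OCC[Si](C)(C)C | intermediate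
18 | asperteretal G2, (2S,3S)-2-{[4-hydroxy-3-(3-methylbut-2-enyl)phenyl]methyl}-3-(4-hydroxyphenyl)-4-methoxy-4-oxobutanoic acid | COC(=O)[C@H](c1ccc(O)cc1)[C@H](Cc1ccc(O)c(CC=C(C)C)c1)C(=O)O | target

**Step count and risks**

Total: 11 steps. Longest linear sequence: 8 steps (1 → 3 → 4 → 5 → 6 → 12 → 14 → 17 → 18, steps 1, 2, 3, 4, 7, 9, 10, 11).

Steps most likely to fail:

1. Step 10 (proposed new method).
   - What may go wrong: hydride insertion into the hindered, electron-poor trisubstituted alkene may be too slow. Insertion may be reversible, so that the alkene isomerises (E/Z scrambling or migration toward ring B) before CO is captured, which would erode the erythro relationship and the regiochemistry. The prenyl alkene may isomerise or be carbonylated, and face selection by the ligand may be poor.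
   - Fallback (known chemistry): the C2–C3 bond is made instead by auxiliary-controlled displacement of an enantiopure alpha-triflyloxy ester by an imide enolate, a known route to 2,3-disubstituted succinates. It sets out from phosphonate 12 and returns at 17.
   - C3–C4 half: deprotonation of 12 (KN(SiMe3)2, THF, −78 °C) and oxygenation with dry O2 should expel diphenyl phosphate and give 2-(trimethylsilyl)ethyl 3-[3-(3-methylbut-2-enyl)-4-(triisopropylsilyloxy)phenyl]-2-oxopropanoate F1. Hydrogenation over RuCl2[(S)-BINAP] should give 2-(trimethylsilyl)ethyl (2S)-2-hydroxy-3-[3-(3-methylbut-2-enyl)-4-(triisopropylsilyloxy)phenyl]propanoate F2; any minor antipode is removed later as a diastereomer. Tf2O with 2,6-lutidine (CH2Cl2, −78 °C) converts it to 2-(trimethylsilyl)ethyl (2S)-3-[3-(3-methylbut-2-enyl)-4-(triisopropylsilyloxy)phenyl]-2-(trifluoromethylsulfonyloxy)propanoate F3.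
   - C1–C2 half: commercial 4-hydroxyphenylacetic acid is silylated twice (TIPSCl, imidazole) to triisopropylsilyl [4-(triisopropylsilyloxy)phenyl]acetate F4. Its silyl ester is hydrolysed on aqueous K2CO3 work-up to [4-(triisopropylsilyloxy)phenyl]acetic acid F5. DCC/DMAP coupling with (4S)-4-benzyl-1,3-oxazolidin-2-one gives (4S)-4-benzyl-3-{[4-(triisopropylsilyloxy)phenyl]acetyl}-1,3-oxazolidin-2-one F6.
   - Union: the sodium Z enolate of F6 (NaN(SiMe3)2, THF, −78 °C) displaces the triflate of F3 with inversion, the auxiliary fixing C2 and the triflate C3. This should give 2-(trimethylsilyl)ethyl (2S,3S)-4-[(4S)-4-benzyl-2-oxo-1,3-oxazolidin-3-yl]-2-{[3-(3-methylbut-2-enyl)-4-(triisopropylsilyloxy)phenyl]methyl}-4-oxo-3-[4-(triisopropylsilyloxy)phenyl]butanoate F7. Methanolysis of the imide with MeOMgBr (CH2Cl2–MeOH, 0 °C) returns to 17.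

2. Step 9.
   - What may go wrong: with the bulky alpha-benzyl phosphonate and an electron-rich aldehyde, the adduct may equilibrate before elimination, so that kinetic control is lost and the E alkene (ring A trans to the ester) forms in amounts that cannot be separated.
   - Fallback: the alkene geometry is fixed by a stereospecific syn hydrometalation and coupling. It sets out from aldehyde 13 (with bromide 6 as coupling partner), returns at 14, and also bypasses phosphonate 12.
   - Corey–Fuchs homologation of 13 (CBr4, PPh3) gives 1-(2,2-dibromoethenyl)-4-(triisopropylsilyloxy)benzene F8. n-BuLi (2 equiv, THF, −78 °C) and trapping of the acetylide with 2-(trimethylsilyl)ethyl chloroformate give 2-(trimethylsilyl)ethyl 3-[4-(triisopropylsilyloxy)phenyl]prop-2-ynoate F9.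
   - Palladium-catalysed syn hydrostannation (Bu3SnH, Pd(PPh3)4, THF) places tin alpha to the ester and gives 2-(trimethylsilyl)ethyl (E)-2-(tributylstannyl)-3-[4-(triisopropylsilyloxy)phenyl]prop-2-enoate F10, in which ring A is already cis to the ester.
   - Stille coupling of F10 with 6 (Pd2(dba)3, AsPh3, CuI, DMF) proceeds with retention at the alkenyl carbon and returns to 14.

3. Step 1.
   - What may go wrong: O-alkylation and double C-alkylation of the ambident phenoxide may outrun the wanted single ortho C-prenylation.
   - Fallback: the aryl–prenyl bond is made by cross-coupling instead. It sets out from 1 and returns at 4.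
   - Bromination of 1 (Br2, AcOH) gives 3-bromo-4-hydroxybenzaldehyde F11, and silylation (TIPSCl, imidazole, DMF) gives 3-bromo-4-(triisopropylsilyloxy)benzaldehyde F12.
   - Stille coupling of F12 with tributyl(3-methylbut-2-enyl)stannane (Pd(PPh3)4, DMF, 90 °C) should give the linear prenyl arene 4.

**Further compounds**

F1 | step 10 | 2-(trimethylsilyl)ethyl 3-[3-(3-methylbut-2-enyl)-4-(triisopropylsilyloxy)phenyl]-2-oxopropanoate | C[Si](C)(C)CCOC(=O)C(=O)Cc1ccc(O[Si](C(C)C)(C(C)C)C(C)C)c(CC=C(C)C)c1
F2 | step 10 | 2-(trimethylsilyl)ethyl (2S)-2-hydroxy-3-[3-(3-methylbut-2-enyl)-4-(triisopropylsilyloxy)phenyl]propanoate | C[Si](C)(C)CCOC(=O)[C@@H](O)Cc1ccc(O[Si](C(C)C)(C(C)C)C(C)C)c(CC=C(C)C)c1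
F3 | step 10 | 2-(trimethylsilyl)ethyl (2S)-3-[3-(3-methylbut-2-enyl)-4-(triisopropylsilyloxy)phenyl]-2-(trifluoromethylsulfonyloxy)propanoate | C[Si](C)(C)CCOC(=O)[C@@H](OS(=O)(=O)C(F)(F)F)Cc1ccc(O[Si](C(C)C)(C(C)C)C(C)C)c(CC=C(C)C)c1
F4 | step 10 | triisopropylsilyl [4-(triisopropylsilyloxy)phenyl]acetate | CC(C)[Si](OC(=O)Cc1ccc(O[Si](C(C)C)(C(C)C)C(C)C)cc1)(C(C)C)C(C)C
F5 | step 10 | [4-(triisopropylsilyloxy)phenyl]acetic acid | OC(=O)Cc1ccc(O[Si](C(C)C)(C(C)C)C(C)C)cc1
F6 | step 10 | (4S)-4-benzyl-3-{[4-(triisopropylsilyloxy)phenyl]acetyl}-1,3-oxazolidin-2-one | O=C(Cc1ccc(O[Si](C(C)C)(C(C)C)C(C)C)cc1)N1[C@@H](Cc2ccccc2)COC1=O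
F7 | step 10 | 2-(trimethylsilyl)ethyl (2S,3S)-4-[(4S)-4-benzyl-2-oxo-1,3-oxazolidin-3-yl]-2-{[3-(3-methylbut-2-enyl)-4-(triisopropylsilyloxy)phenyl]methyl}-4-oxo-3-[4-(triisopropylsilyloxy)phenyl]butanoate | O=C([C@H](c1ccc(O[Si](C(C)C)(C(C)C)C(C)C)cc1)[C@H](Cc1ccc(O[Si](C(C)C)(C(C)C)C(C)C)c(CC=C(C)C)c1)C(=O)OCC[Si](C)(C)C)N1[C@@H](Cc2ccccc2)COC1=O
F8 | step 9 | 1-(2,2-dibromoethenyl)-4-(triisopropylsilyloxy)benzene | BrC(Br)=Cc1ccc(O[Si](C(C)C)(C(C)C)C(C)C)cc1
F9 | step 9 | 2-(trimethylsilyl)ethyl 3-[4-(triisopropylsilyloxy)phenyl]prop-2-ynoate | C[Si](C)(C)CCOC(=O)C#Cc1ccc(O[Si](C(C)C)(C(C)C)C(C)C)cc1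
F10 | step 9 | 2-(trimethylsilyl)ethyl (E)-2-(tributylstannyl)-3-[4-(triisopropylsilyloxy)phenyl]prop-2-enoate | C[Si](C)(C)CCOC(=O)/C([Sn](CCCC)(CCCC)CCCC)=C\c1ccc(O[Si](C(C)C)(C(C)C)C(C)C)cc1
F11 | step 1 | 3-bromo-4-hydroxybenzaldehyde | O=Cc1ccc(O)c(Br)c1
F12 | step 1 | 3-bromo-4-(triisopropylsilyloxy)benzaldehyde | O=Cc1ccc(O[Si](C(C)C)(C(C)C)C(C)C)c(Br)c1
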